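**Plan**

1. Locants: ligustilide numbering, unprimed for the lactone on cyclohexene ring A (C3a, C4–C7, C7a), primed for the lactone on the bicyclo[2.2.2]octene (ring B: C3a', C4'–C7', C7a'); ring C is C6–C7–C4'–C3a'–C7a'–C7'.
2. Cuts: both butylidene lactones → enynoic acids → enol triflates of a bis(β-keto ester); then C3a–C7a (Dieckmann, ring A) and C4'–C5' (dienolate alkylation, ring B); last C6–C7 and C7'–C7a' of ring C (Diels–Alder).
3. Enabling feature: C7' and C6 are cis carbons flanked by the carbinol C6' and by C5, so with C5 as a carbonyl they are the alkene of a 5-substituted furan-2(5H)-one; C7a'/C3a' are the α-carbon and ketone of a β-keto ester, i.e. the end of a 2-silyloxy diene.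
4. Forward: diene 7 (steps 1–4) and butenolide 9 (step 5) give ring C (step 6); the lactone, a temporary ring and activating group, is opened and its carbonyl C5 reduced and homologated (steps 7–9); ring B (step 10), ring A (step 11), then both lactones at once (steps 12–15).
5. Stereochemistry: only C6' is bought (in 8); it sets C6, C7 and C7' in the cycloaddition (anti face, cis fusion, endo), and C4' follows as the bridgehead formed on the face that carries C6'.

Key step: step 6

Assumption: (5R)-5-(hydroxymethyl)furan-2(5H)-one (8) is taken as a purchasable compound like its (5S)-antipode; both are the known two-step products (Z-selective Wittig olefination, acid lactonisation) of the glyceraldehyde acetonides.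

**Route**

Step 1
Reactants: 1 tert-butyl acetate; 2 acrolein
Product: 3 tert-butyl 3-hydroxypent-4-enoate (racemic)
Conditions: LiN(iPr)2, THF, −78 °C; then 2; aq. NH4Cl
Reagents that add atoms: none
Why: The lithium ester enolate should add 1,2 to the enal at low temperature (ester aldol addition), and the racemic carbinol centre is oxidised away in step 3.

Step 2
Reactants: 3 tert-butyl 3-hydroxypent-4-enoate; 4 tert-butyl but-3-enoate
Product: 5 di-tert-butyl (4E)-3-hydroxyhept-4-enedioate (racemic)
Conditions: second-generation Hoveyda–Grubbs catalyst (5 mol %), 4 (3 equiv), CH2Cl2, 40 °C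
Reagents that add atoms: none
Why: Olefin cross-metathesis between the secondary allylic alcohol and the more reactive terminal alkene used in excess should give the E-alkene with loss of ethene.

Step 3
Reactants: 5 di-tert-butyl (4E)-3-hydroxyhept-4-enedioate
Product: 6 di-tert-butyl (4E)-3-oxohept-4-enedioate
Conditions: Dess–Martin periodinane, CH2Cl2, 0 °C to rt
Reagents that add atoms: none
Why: Dess–Martin oxidation of the allylic alcohol under non-basic conditions should give the enone without moving the double bond.

Step 4
Reactants: 6 di-tert-butyl (4E)-3-oxohept-4-enedioate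
Product: 7 di-tert-butyl (2Z,4E)-3-[(tert-butyldimethylsilyl)oxy]hepta-2,4-dienedioate
Conditions: NaH (1.05 equiv), THF, 0 °C; then TBSCl, 0 °C to rt
Reagents that add atoms: tert-butyl(chloro)dimethylsilane, CC(C)(C)[Si](C)(C)Cl
Why: The sodium enolate forms at the most acidic CH2 between the two carbonyl groups, is held Z by chelation and is silylated on oxygen (silyl enol ether formation), which fixes the 2-silyloxy diene with the ester on the outside.

Step 5
Reactants: 8 (5R)-5-(hydroxymethyl)furan-2(5H)-one
Product: 9 [(2R)-5-oxo-2,5-dihydrofuran-2-yl]methyl 4-methylbenzenesulfonate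
Conditions: TsCl, pyridine, CH2Cl2, 0 °C
Reagents that add atoms: 4-methylbenzenesulfonyl chloride, Cc1ccc(cc1)S(Cl)(=O)=O
Why: Sulfonylation of the primary alcohol with a weak base (tosylate formation) should leave the base-sensitive γ-position of the butenolide untouched.

Step 6
Reactants: 7 di-tert-butyl (2Z,4E)-3-[(tert-butyldimethylsilyl)oxy]hepta-2,4-dienedioate; 9 [(2R)-5-oxo-2,5-dihydrofuran-2-yl]methyl 4-methylbenzenesulfonate
Product: 10 cis-fused lactone cycloadduct (ring C formed; C5 is the lactone carbonyl, the ring oxygen sits on C6')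
Conditions: 7 (1.5 equiv), toluene, 145 °C (sealed tube), 2,6-di-tert-butyl-4-methylphenol (cat.)
Reagents that add atoms: none
Why: This is a thermal Diels–Alder reaction with normal electron demand between the 2-silyloxy diene ester and the α,β-unsaturated lactone, of the type known for 2-silyloxy dienes and 5-substituted furan-2(5H)-ones (a stepwise double Michael path would give the same product). It closes ring C as a six-membered ring by suprafacial [4+2] addition, the nucleophilic diene end C7a' bonding to the lactone β-carbon C7' and the other end C7 to the α-carbon C6, which is the "para" orientation of silyloxy and carbonyl and the "ortho" orientation of the C7 arm. C6 and C7' come out cis because the dienophile is a Z-alkene locked in the five-membered lactone, and their absolute sense is set by attack on the face anti to the CH2OTs group of the bought centre C6'. C7 is set by the endo transition state (lactone carbonyl under the diene) together with the E geometry of the diene, which puts the CH2CO2tBu arm cis to the lactone; C7a' is also formed but becomes trigonal again in step 10. The step needs regio-, facial and endo selectivity, secured in turn by the push–pull polarisation of the diene, by the resident stereocentre next to the reacting alkene and by secondary overlap with the lactone carbonyl.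

Step 7
Reactants: 10 cis-fused lactone cycloadduct; 11 methyl (triphenylphosphoranylidene)acetate
Product: 13 hydroxy enoate, via lactol 12 (not isolated)
Conditions: iBu2AlH (1.1 equiv), CH2Cl2, −78 °C; then 11, MeOH, −78 °C to rt; aq. potassium sodium tartrate
Reagents that add atoms: none
Why: Half-reduction of the γ-lactone should stop at the aluminium-bound lactol, whose open hydroxy aldehyde is trapped by the stabilised ylide (one-pot hydride reduction–Wittig olefination), which opens the temporary ring and adds C4 and C3a.

Step 8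
Reactants: 13 hydroxy enoate
Product: 14 silyl ether of 13 at the C6' oxygen
Conditions: TBSOTf, 2,6-lutidine, CH2Cl2, −78 °C
Reagents that add atoms: tert-butyldimethylsilyl trifluoromethanesulfonate, CC(C)(C)[Si](C)(C)OS(=O)(=O)C(F)(F)F
Why: Silylation of the freed secondary alcohol (silyl ether formation) blocks both oxa-Michael closure onto the enoate and epoxide formation with the neighbouring tosylate.

Step 9
Reactants: 14 silyl ether of 13
Product: 15 saturated methyl ester (C6 now carries CH2CH2CO2Me)
Conditions: H2 (1 atm), Pd/C, EtOAc, rt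
Reagents that add atoms: none
Why: Heterogeneous hydrogenation should saturate the unhindered disubstituted enoate much faster than the trisubstituted silyl enol ether, and no stereocentre is formed.

Step 10
Reactants: 15 saturated methyl ester
Product: 16 bicyclo[2.2.2]oct-2-ene (ring B closed)
Conditions: LiN(SiMe3)2 (1.05 equiv), THF, −78 to 0 °C
Reagents that add atoms: none
Why: The proton at C7a', α to the ester and allylic to the enol ether, is the most acidic, and its dienolate can reach the tosylate only through C4' (intramolecular γ-alkylation of an ester dienolate, six-membered closure across the 1,4-positions of ring C), which should form the bicyclo[2.2.2]octene, move the double bond to C3a'=C7a' and fix C4' as a bridgehead on the face that already carries C6'.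

Step 11
Reactants: 16 bicyclo[2.2.2]oct-2-ene
Product: 18 bis(β-keto ester), via silyl enol ether 17 (not isolated)
Conditions: KOtBu (2.5 equiv), THF, 0 °C to rt; then 1 M HCl, THF, 0 °C
Reagents that add atoms: none
Why: In this Dieckmann condensation the enolate α to the tert-butyl ester attacks the methyl ester, which is possible only because both arms are cis on the C6–C7 bridge, and the acidic work-up should hydrolyse the silyl enol ether (a vinylogous silyl carbonate) but not the alkyl silyl ether.

Step 12
Reactants: 18 bis(β-keto ester)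
Product: 19 bis(enol triflate)
Conditions: Tf2O (2.4 equiv), iPr2NEt, CH2Cl2, −78 to 0 °C
Reagents that add atoms: trifluoromethanesulfonic anhydride, O=S(=O)(OS(=O)(=O)C(F)(F)F)C(F)(F)F
Why: Each β-keto ester can enolise only between its two carbonyl groups (the other α-carbon of ring B is a bridgehead), so O-sulfonylation should give the two ring enol triflates with triflate cis to ester (enol triflate formation).

Step 13
Reactants: 19 bis(enol triflate); 20 pent-1-yne
Product: 21 bis(enyne) di-tert-butyl ester
Conditions: 20 (3 equiv), PdCl2(PPh3)2 (5 mol %), CuI (10 mol %), Et3N, THF, rt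
Reagents that add atoms: none
Why: Twofold Sonogashira coupling of the activated β-triflyloxy enoates with the terminal alkyne installs C3/C3' and both butyl chains, each alkyne held cis to its ester by the ring.

Step 14
Reactants: 21 bis(enyne) di-tert-butyl ester
Product: 22 hydroxy diacid
Conditions: CF3CO2H/CH2Cl2/H2O (10:10:1), 0 °C to rt
Reagents that add atoms: none
Why: Acidolysis should remove both tert-butyl esters as 2-methylpropene and the silyl ether in one operation (global acidic deprotection).

Step 15
Reactants: 22 hydroxy diacid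
Product: 23 target compound
Conditions: Ag2CO3 (10 mol %), DMF, rt, dark
Reagents that add atoms: none
Why: Silver-catalysed 5-exo-dig cyclisation of each (Z)-2-en-4-ynoic acid by anti addition of the carboxylate across the alkyne should give both Z-butylidene butenolides without touching a stereocentre.

**Compound list**

1 | tert-butyl acetate | CC(=O)OC(C)(C)C | starting material
2 | acrolein (prop-2-enal) | C=CC=O | starting material
3 | tert-butyl 3-hydroxypent-4-enoate (racemic) | C=CC(O)CC(=O)OC(C)(C)C | intermediate
4 | tert-butyl but-3-enoate | C=CCC(=O)OC(C)(C)C | starting material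
5 | di-tert-butyl (4E)-3-hydroxyhept-4-enedioate (racemic) | CC(C)(C)OC(=O)CC(O)/C=C/CC(=O)OC(C)(C)C | intermediate
6 | di-tert-butyl (4E)-3-oxohept-4-enedioate | CC(C)(C)OC(=O)CC(=O)/C=C/CC(=O)OC(C)(C)C | intermediate
7 | di-tert-butyl (2Z,4E)-3-[(tert-butyldimethylsilyl)oxy]hepta-2,4-dienedioate | CC(C)(C)OC(=O)/C=C(O[Si](C)(C)C(C)(C)C)/C=C/CC(=O)OC(C)(C)C | intermediate
8 | (5R)-5-(hydroxymethyl)furan-2(5H)-one | OC[C@H]1C=CC(=O)O1 | starting material
9 | [(2R)-5-oxo-2,5-dihydrofuran-2-yl]methyl 4-methylbenzenesulfonate | Cc1ccc(cc1)S(=O)(=O)OC[C@H]1C=CC(=O)O1 | intermediate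
10 | cycloadduct: tert-butyl 7-(2-tert-butoxy-2-oxoethyl)-5-[(tert-butyldimethylsilyl)oxy]-1-oxo-3-[(tosyloxy)methyl]-1,3,3a,4,7,7a-hexahydro-2-benzofuran-4-carboxylate; cis ring fusion, H-3a, H-4, H-7 and H-7a on one face, CH2OTs on the convex face (H-3 trans to H-3a) | O=C1[C@@H]2[C@H]([C@H](COS(=O)(=O)c3ccc(C)cc3)O1)[C@H](C(=O)OC(C)(C)C)C(O[Si](C)(C)C(C)(C)C)=C[C@@H]2CC(=O)OC(C)(C)C | intermediate
11 | methyl (triphenylphosphoranylidene)acetate | COC(=O)C=P(c1ccccc1)(c1ccccc1)c1ccccc1 | starting material
12 | lactol of 10 (C5 as hemiacetal carbon, anomeric mixture) | OC1[C@@H]2[C@H]([C@H](COS(=O)(=O)c3ccc(C)cc3)O1)[C@H](C(=O)OC(C)(C)C)C(O[Si](C)(C)C(C)(C)C)=C[C@@H]2CC(=O)OC(C)(C)C | intermediate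
13 | hydroxy enoate: ring-C cyclohexene with four cis substituents (CO2tBu on C7a', 1-hydroxy-2-(tosyloxy)ethyl on C7', (E)-CH=CH–CO2Me on C6, CH2CO2tBu on C7) and the silyl enol ether C3a'(OTBS)=C4' | COC(=O)/C=C/[C@@H]1[C@H]([C@H](COS(=O)(=O)c2ccc(C)cc2)O)[C@H](C(=O)OC(C)(C)C)C(O[Si](C)(C)C(C)(C)C)=C[C@@H]1CC(=O)OC(C)(C)C | intermediate
14 | 13 with the C6' hydroxyl as tert-butyldimethylsilyl ether | COC(=O)/C=C/[C@@H]1[C@H]([C@H](COS(=O)(=O)c2ccc(C)cc2)O[Si](C)(C)C(C)(C)C)[C@H](C(=O)OC(C)(C)C)C(O[Si](C)(C)C(C)(C)C)=C[C@@H]1CC(=O)OC(C)(C)C | intermediate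
15 | 14 with the C6 side chain saturated to CH2CH2CO2Me | COC(=O)CC[C@@H]1[C@H]([C@H](COS(=O)(=O)c2ccc(C)cc2)O[Si](C)(C)C(C)(C)C)[C@H](C(=O)OC(C)(C)C)C(O[Si](C)(C)C(C)(C)C)=C[C@@H]1CC(=O)OC(C)(C)C | intermediate
16 | bicyclo[2.2.2]oct-2-ene: CO2tBu on C7a', OTBS on C3a', OTBS on C6' (syn to the alkene bridge), cis arms CH2CH2CO2Me on C6 and CH2CO2tBu on C7 (both syn to the C5'–C6' bridge) | COC(=O)CC[C@@H]1[C@H]2C(C(=O)OC(C)(C)C)=C(O[Si](C)(C)C(C)(C)C)[C@H](C[C@@H]2O[Si](C)(C)C(C)(C)C)[C@@H]1CC(=O)OC(C)(C)C | intermediate
17 | tricyclic β-keto ester (ring A closed, ketone at C3a, CO2tBu on C7a) with the ring-B silyl enol ether still in place | O=C1CC[C@@H]2[C@H]3C(C(=O)OC(C)(C)C)=C(O[Si](C)(C)C(C)(C)C)[C@H](C[C@@H]3O[Si](C)(C)C(C)(C)C)[C@@H]2C1C(=O)OC(C)(C)C | intermediate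
18 | bis(β-keto ester): ketones at C3a and C3a', tert-butyl esters on C7a and C7a' (both epimerisable), OTBS on C6' | O=C1CC[C@@H]2[C@H]3C(C(=O)OC(C)(C)C)C(=O)[C@H](C[C@@H]3O[Si](C)(C)C(C)(C)C)[C@@H]2C1C(=O)OC(C)(C)C | intermediate
19 | bis(enol triflate): C3a(OTf)=C7a(CO2tBu) and C3a'(OTf)=C7a'(CO2tBu) | CC(C)(C)OC(=O)C1=C(OS(=O)(=O)C(F)(F)F)CC[C@@H]2[C@H]3C(C(=O)OC(C)(C)C)=C(OS(=O)(=O)C(F)(F)F)[C@H](C[C@@H]3O[Si](C)(C)C(C)(C)C)[C@H]12 | intermediate
20 | pent-1-yne | CCCC#C | starting material
21 | bis(enyne) di-tert-butyl ester: pent-1-ynyl groups on C3a and C3a' | CC(C)(C)OC(=O)C1=C(C#CCCC)CC[C@@H]2[C@H]3C(C(=O)OC(C)(C)C)=C(C#CCCC)[C@H](C[C@@H]3O[Si](C)(C)C(C)(C)C)[C@H]12 | intermediate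
22 | hydroxy diacid: 21 without the two tert-butyl groups and the silyl group | OC(=O)C1=C(C#CCCC)CC[C@@H]2[C@H]3C(C(O)=O)=C(C#CCCC)[C@H](C[C@@H]3O)[C@H]12 | intermediate
23 | target compound (both butylidene groups Z) | CCC/C=C1\OC(=O)C2=C1CC[C@@H]1[C@H]3C4=C(/C(=C/CCC)OC4=O)[C@H](C[C@@H]3O)[C@H]21 | target

**Summary**

Total step count: 15. Longest linear sequence: 14 steps (steps 1–4 and 6–15, from tert-butyl acetate).

Steps most likely to fail:

Step 6. The ester-bearing diene may react too slowly with the butenolide at a temperature that the tosylate and the silyl enol ether survive, and the endo preference that sets C7 may erode on heating. Fallback: the two bonds are made one after the other by catalysed conjugate additions instead of a thermal cycloaddition. Starting again from 7 and 9 with catalytic TBSOTf in CH2Cl2 at −78 °C, Mukaiyama–Michael addition of C7a' to C7' (anti to CH2OTs) with silyl transfer should give the silyl ketene acetal F1. On warming, its C6 should add to the enone carbon C7 in a second, intramolecular Mukaiyama–Michael addition that returns the silyl group to the C3a' oxygen and rejoins the route at 10.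

Step 10. The base may instead remove a proton next to a side-chain ester (premature Claisen-type chemistry), or the dienolate may attack through oxygen or eliminate the tosylate rather than alkylate at C4'. Fallback: the nucleophile is changed from the silyl dienolate to the dianion of the free β-keto ester. From 15, dilute HCl in THF should remove the enol silyl group to give the monocyclic β-keto ester F2. NaH followed by LiN(iPr)2 forms the dianion, whose γ-carbon C4' displaces the tosylate to give the bicyclic β-keto ester F3. KOtBu then closes ring A by Dieckmann condensation and the route is rejoined at 18.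

Step 7. The freed C6' hydroxyl may close onto the new enoate (oxa-Michael) or onto the neighbouring tosylate (epoxide), the lactol may be over-reduced, and the transient aldehyde may epimerise at C6. Fallback: the lactone is opened and the alcohol capped before any aldehyde or enoate exists. From 10, AlMe3 and N,O-dimethylhydroxylamine hydrochloride should give the hydroxy N-methoxy-N-methylamide F4. TBSOTf with 2,6-lutidine gives the silyl ether F5, iBu2AlH reduces the amide to the aldehyde F6, and olefination with 11 rejoins the route at 14.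

Further compounds

F1 | step 6 | silyl ketene acetal: 2-[(tert-butyldimethylsilyl)oxy]-4,5-dihydrofuran carrying CH2OTs on C6' and, trans to it on C7', the CH(CO2tBu)–C(=O)–CH=CH–CH2CO2tBu chain | CC(C)(C)[Si](C)(C)OC1=C[C@H]([C@H](COS(=O)(=O)c2ccc(C)cc2)O1)C(C(=O)OC(C)(C)C)C(=O)/C=C/CC(=O)OC(C)(C)C
F2 | step 10 | monocyclic β-keto ester: 15 with the ring-C silyl enol ether hydrolysed to the C3a' ketone | COC(=O)CC[C@@H]1[C@H]([C@H](COS(=O)(=O)c2ccc(C)cc2)O[Si](C)(C)C(C)(C)C)C(C(=O)OC(C)(C)C)C(=O)C[C@@H]1CC(=O)OC(C)(C)C
F3 | step 10 | bicyclo[2.2.2]octanone β-keto ester: ring B closed, ketone at C3a', both ester arms still open | COC(=O)CC[C@@H]1[C@H]2C(C(=O)OC(C)(C)C)C(=O)[C@H](C[C@@H]2O[Si](C)(C)C(C)(C)C)[C@@H]1CC(=O)OC(C)(C)C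
F4 | step 7 | hydroxy N-methoxy-N-methylamide: 10 with the lactone opened at C5 by the amine | CON(C)C(=O)[C@@H]1[C@H]([C@H](COS(=O)(=O)c2ccc(C)cc2)O)[C@H](C(=O)OC(C)(C)C)C(O[Si](C)(C)C(C)(C)C)=C[C@@H]1CC(=O)OC(C)(C)C
F5 | step 7 | tert-butyldimethylsilyl ether of F4 at the C6' oxygen | CON(C)C(=O)[C@@H]1[C@H]([C@H](COS(=O)(=O)c2ccc(C)cc2)O[Si](C)(C)C(C)(C)C)[C@H](C(=O)OC(C)(C)C)C(O[Si](C)(C)C(C)(C)C)=C[C@@H]1CC(=O)OC(C)(C)C
F6 | step 7 | aldehyde: F5 with C5 reduced to CHO | O=C[C@@H]1[C@H]([C@H](COS(=O)(=O)c2ccc(C)cc2)O[Si](C)(C)C(C)(C)C)[C@H](C(=O)OC(C)(C)C)C(O[Si](C)(C)C(C)(C)C)=C[C@@H]1CC(=O)OC(C)(C)C
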